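## Retrosynthetic overview

1. Labels: O1, C2 (OCH), C3 (aryl-bearing), C4, C4a, C5, C6 (C=O), C7 (carbinol), C8 (CH2), C8a (quaternary, O-bearing), Ca (CH on catechol ring B), Cb (CH bearing the benzyl group). Ring A is C4a–C8a, ring C is the aryl on C3, ring D is the aryl of the benzyl group.
2. Feature: the tetrahydrofuran O1–C2–Cb–Ca–C8a shares O1, C2 and C8a with the dihydropyran O1–C2–C3=C4–C4a–C8a in an 8-oxabicyclo[3.2.1]octadiene. It is the sum of O1–C8a–Ca (a para-quinol oxygen beside a carbon that a para-hydroxyphenyl group can turn into a quinone methide) and C2–Cb (β and α carbons of an aryl enone once the benzyl CH2 is written as C=O).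
3. Disconnections, backwards: the C7–ring B bond (Friedel–Crafts hydroxyalkylation of the unmasked C7 ketone), then benzyl CH2 back to aroyl C=O, then Cb–Ca and O1–C2 in one operation back to a monocyclic (S)-para-quinol.
4. The quinol comes from a ring A phenol by singlet-oxygen para-hydroxylation and resolution. The phenol comes from four arenes by Knoevenagel condensation (C3=C4, with a nitrile as C2 so that C2 ends cis to C4a), Negishi benzylation (C8a–Ca) and aldol condensation (C2=Cb).
5. Ring order: the ring A dienone first, then dihydropyran, tetrahydrofuran and cycloheptene together, and the bicyclo[3.3.1]nonane ring last.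

Key step: step 20

Remark: exo means on the O1 side and endo means on the side of the C3=C4–C4a bridge of the oxabicyclo[3.2.1]octadiene; it is assumed that the (S)-fraction of step 18 is identified by anomalous-dispersion X-ray analysis or ECD before it is carried on.

## Route

Step 1
Reactants: 1 2-bromo-4,5-dimethoxybenzaldehyde
Product: 2 2-bromo-4,5-dihydroxybenzaldehyde
Conditions: BBr3 (2.5 equiv), CH2Cl2, −78 °C to rt; then H2O
Reagents that add atoms: none
Why: Lewis-acid aryl methyl ether cleavage frees both oxygens of a ring A building block that already carries bromine at the future C8a, which sidesteps a bromination that a free or acetal-protected catechol would misdirect.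

Step 2
Reactants: 2 2-bromo-4,5-dihydroxybenzaldehyde
Product: 3 2-bromo-5-hydroxy-4-(methoxymethoxy)benzaldehyde
Conditions: MOMCl (1.05 equiv), K2CO3 (1.0 equiv), acetone, 0 °C to rt
Reagents that add atoms: chloromethyl methyl ether (MOMCl), COCCl
Why: Williamson-type O-alkylation under one equivalent of weak base takes the hydroxyl para to the formyl group, the more acidic one and the future C7 oxygen, and puts on it an acetal ether that can later leave from an enol oxygen under mild acid.

Step 3
Reactants: 3 2-bromo-5-hydroxy-4-(methoxymethoxy)benzaldehyde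
Product: 4 2-bromo-4-(methoxymethoxy)-5-(tetrahydropyran-2-yloxy)benzaldehyde (racemic acetal carbon)
Conditions: 3,4-dihydro-2H-pyran, PPTS (cat.), CH2Cl2, rt
Reagents that add atoms: 3,4-dihydro-2H-pyran, C1=COCCC1
Why: Acid-catalysed acetalisation masks the future C6 phenol as a THP ether that withstands methoxide, organozinc, hydride and amide bases yet is cleaved under milder acid than the MOM ethers, its racemic acetal centre being of no consequence because it leaves in step 16.

Step 4
Reactants: 5 2,6-dimethoxyphenol
Product: 6 1,3-dimethoxy-2-(methoxymethoxy)benzene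
Conditions: NaH, MOMCl, THF–DMF, 0 °C to rt
Reagents that add atoms: chloromethyl methyl ether (MOMCl), COCCl
Why: Williamson-type O-alkylation of the sodium phenoxide protects the hindered ring C hydroxyl in the same acid-labile form as the other phenols.

Step 5
Reactants: 6 1,3-dimethoxy-2-(methoxymethoxy)benzene
Product: 7 1-bromo-2,4-dimethoxy-3-(methoxymethoxy)benzene
Conditions: NBS, MeCN, 0 °C to rt
Reagents that add atoms: N-bromosuccinimide, O=C1CCC(=O)N1Br
Why: Electrophilic aromatic bromination of a 1,2,3-trioxygenated benzene goes para to a flanking methoxy group, the carbon that has to be bonded to C3, and NBS keeps the medium free of the HBr that would strip the MOM group.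

Step 6
Reactants: 7 1-bromo-2,4-dimethoxy-3-(methoxymethoxy)benzene
Product: 8 2-[2,4-dimethoxy-3-(methoxymethoxy)phenyl]acetonitrile
Conditions: Me3SiCH2CN, Pd2(dba)3 (2 mol %), Xantphos (4 mol %), ZnF2 (0.6 equiv), DMF, 90 °C
Reagents that add atoms: (trimethylsilyl)acetonitrile, C[Si](C)(C)CC#N
Why: Palladium-catalysed α-arylation of a nitrile, in which ZnF2 transfers the cyanomethyl group from silicon, gives the monoarylated acetonitrile in one step and tolerates the ortho-methoxy group and the acetal.

Step 7
Reactants: 4 2-bromo-4-(methoxymethoxy)-5-(tetrahydropyran-2-yloxy)benzaldehyde; 8 2-[2,4-dimethoxy-3-(methoxymethoxy)phenyl]acetonitrile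
Product: 9 (Z)-3-[2-bromo-4-(methoxymethoxy)-5-(tetrahydropyran-2-yloxy)phenyl]-2-[2,4-dimethoxy-3-(methoxymethoxy)phenyl]acrylonitrile
Conditions: NaOMe (0.5 equiv), MeOH, rt to 50 °C
Reagents that add atoms: none
Why: Knoevenagel condensation of an arylacetonitrile with a benzaldehyde gives the (Z)-2,3-diarylacrylonitrile with the aryl rings trans, so that the slim nitrile carbon (future C2) ends cis to ring A as the later pyran closure requires, a geometry that the corresponding arylacetaldehyde aldol condensation would deliver the wrong way round.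

Step 8
Reactants: 10 3,4-dihydroxybenzaldehyde
Product: 11 3-hydroxy-4-(triisopropylsilyloxy)benzaldehyde
Conditions: TIPSCl (1.05 equiv), imidazole, CH2Cl2–DMF, 0 °C
Reagents that add atoms: triisopropylsilyl chloride, CC(C)[Si](Cl)(C(C)C)C(C)C
Why: Silylation under mild base selects the more acidic hydroxyl para to the formyl group, which is the oxygen para to the future Ca that must be unmasked alone before the key step, and the bulky TIPS group resists migration to the neighbouring oxygen.

Step 9
Reactants: 11 3-hydroxy-4-(triisopropylsilyloxy)benzaldehyde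
Product: 12 3-(methoxymethoxy)-4-(triisopropylsilyloxy)benzaldehyde
Conditions: MOMCl, i-Pr2NEt, CH2Cl2, 0 °C to rt
Reagents that add atoms: chloromethyl methyl ether (MOMCl), COCCl
Why: Williamson-type O-alkylation under an amine base protects the remaining hydroxyl without forming enough free phenoxide to move the silyl group.

Step 10
Reactants: 12 3-(methoxymethoxy)-4-(triisopropylsilyloxy)benzaldehyde
Product: 13 [3-(methoxymethoxy)-4-(triisopropylsilyloxy)phenyl]methanol
Conditions: NaBH4, THF–EtOH, 0 °C
Reagents that add atoms: none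
Why: Borohydride reduction of the aldehyde gives the benzylic alcohol and leaves the acetal and the silyl ether alone.

Step 11
Reactants: 13 [3-(methoxymethoxy)-4-(triisopropylsilyloxy)phenyl]methanol
Product: 14 4-(chloromethyl)-2-(methoxymethoxy)-1-(triisopropylsilyloxy)benzene
Conditions: PPh3, NCS, THF, 0 °C
Reagents that add atoms: N-chlorosuccinimide, O=C1CCC(=O)N1Cl
Why: Appel-type chlorination through the chlorophosphonium salt runs under neutral conditions, so neither the MOM nor the TIPS ether is lost, and the weakly donating silyloxy group keeps the benzylic chloride stable enough to handle.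

Step 12
Reactants: 14 4-(chloromethyl)-2-(methoxymethoxy)-1-(triisopropylsilyloxy)benzene; 9 (Z)-bromo acrylonitrile
Product: 16 (Z)-acrylonitrile of 9 in which Br at C8a is replaced by the 3-(methoxymethoxy)-4-(triisopropylsilyloxy)benzyl group, via benzylzinc chloride 15 (not isolated)
Conditions: Zn dust, LiCl, THF, 25 °C; then 9, Pd(OAc)2 (2 mol %), SPhos (4 mol %), THF, 25 to 40 °C
Reagents that add atoms: none
Why: LiCl-assisted zinc insertion followed by Negishi cross-coupling on zerovalent palladium with a bulky biaryl phosphine forms the C8a–Ca bond at the hindered electron-rich bromide, and running it on nitrile 9 rather than on aldehyde 4 removes the risk that the benzylic zinc reagent adds to a formyl group.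

Step 13
Reactants: 16 (Z)-acrylonitrile carrying rings A, B and C
Product: 18 (Z)-2,3-diarylacrolein (formyl carbon C2 cis to ring A), via N-alumino aldimine 17 (not isolated)
Conditions: i-Bu2AlH (1.3 equiv), toluene, −78 °C; then aq. potassium sodium tartrate (KNaC4H4O6), 0 °C
Reagents that add atoms: water, O
Why: Partial hydride reduction of the nitrile stops at the N-alumino aldimine, and its cold near-neutral hydrolysis should give the enal with the C3=C4 geometry intact because no nucleophile or strong acid is present that could add reversibly at C4.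

Step 14
Reactants: 19 1-(4-hydroxy-2-methoxyphenyl)ethanone
Product: 20 1-[2-methoxy-4-(methoxymethoxy)phenyl]ethanone
Conditions: MOMCl, i-Pr2NEt, CH2Cl2, 0 °C to rt
Reagents that add atoms: chloromethyl methyl ether (MOMCl), COCCl
Why: Williamson-type O-alkylation of the acidic para-acyl phenol keeps ring D neutral, so that the later enone is not deactivated as a vinylogous carboxylate.

Step 15
Reactants: 20 1-[2-methoxy-4-(methoxymethoxy)phenyl]ethanone; 18 (Z)-2,3-diarylacrolein
Product: 23 (2E,4E)-1-(ring D)-4-(ring C)-5-(ring A)penta-2,4-dien-1-one with C6–OTHP and ring B–OTIPS, via aldol adduct 21 (not isolated), via allylic mesylate 22 (not isolated)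
Conditions: 20, LiN(SiMe3)2, THF, −78 °C; 18; then MsCl, Et3N, −78 to 0 °C
Reagents that add atoms: none
Why: Directed aldol addition of the lithium enolate to the formyl group, followed by mesylation and E1cB elimination, is a stepwise Claisen–Schmidt condensation that gives the (E)-C2=Cb bond without hydroxide and so spares the aryl silyl ether and the C3=C4 geometry.

Step 16
Reactants: 23 fully protected dienone
Product: 24 ring A phenol (C6–OH free, all other groups as in 23)
Conditions: PPTS (0.2 equiv), MeOH–CH2Cl2, 35 °C
Reagents that add atoms: none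
Why: Acid-catalysed transacetalisation to methanol removes the easily ionised aryl THP acetal under conditions too mild for aryl MOM ethers or the aryl TIPS ether.

Step 17
Reactants: 24 ring A phenol
Product: 26 racemic para-quinol (C8a–OH, C6 dienone, C7–OMOM), via para-hydroperoxide 25 (not isolated)
Conditions: O2, methylene blue (2 mol %), 630 nm LED, CH2Cl2–MeOH, −10 °C; then PPh3 (1.0 equiv), 0 °C
Reagents that add atoms: dioxygen, O=O
Why: Sensitised photooxygenation of a para-alkylphenol delivers singlet oxygen across C6 and C8a to give the para-hydroperoxydienone that PPh3 reduces to the quinol, a para-specific mode chosen because trivalent-iodine oxidants attack a 2-alkoxyphenol at the alkoxy-bearing ortho carbon C7, while red light excites only the dye and C8a is formed without facial bias.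

Step 18
Reactants: 26 racemic para-quinol
Product: 27 (S)-para-quinol (C8a S)
Conditions: preparative SFC, immobilised amylose tris(3,5-dimethylphenylcarbamate) phase, CO2–i-PrOH
Reagents that add atoms: none
Why: Chromatographic resolution on a chiral phase works here because C8a is the only stereocentre of 26, and the retained (S)-enantiomer fixes the absolute configuration from which all later centres are derived.

Step 19
Reactants: 27 (S)-para-quinol silyl ether
Product: 28 (S)-para-quinol with a 4-hydroxy-3-(methoxymethoxy)benzyl group on C8a and the (2E,4E)-dienone chain on C4a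
Conditions: Bu4NF (1.1 equiv), AcOH (1.2 equiv), THF, 0 °C
Reagents that add atoms: none
Why: Fluoride-induced desilylation buffered with acetic acid frees the phenol para to Ca without leaving a basic medium that would start the annulation early.

Step 20
Reactants: 28 (S)-para-quinol phenol
Product: 31 8-oxabicyclo[3.2.1]octadiene fused to the ring A dienone (C2 S, Cb S, Ca R, C8a S; aroyl exo on Cb; ring B endo on Ca), via dihydropyran ketone 29 (not isolated), via quinone methide 30 (not isolated)
Conditions: Cs2CO3 (0.5 equiv), 4 Å MS, MeCN, 23 °C, 1 h; then Ag2O (1.1 equiv), dark, 23 °C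
Reagents that add atoms: none
Why: Proposed new method: Cs2CO3 first sets up a reversible oxa-Michael equilibrium in which the quinol oxygen O1 adds to C2, the β-carbon of the aroyl-activated C2=Cb bond held cis to C4a (6-exo-trig, dihydropyran 29), and Ag2O then removes two electrons and two protons from the 4-hydroxybenzyl unit to give the neutral methide 30, whose carbon Ca is attacked by the enolate carbon Cb (5-exo-trig for the tetrahydrofuran, the same bond closing the seven-membered carbocycle C2–C3–C4–C4a–C8a–Ca–Cb) with rearomatisation to the phenoxide. The closest known reactions are the base-mediated oxa-Michael/1,6-addition annulations of hydroxyl-bearing para-quinone methides with enones and the Ag2O oxidation of 4-alkyl-2-alkoxyphenols to methides for intramolecular capture, the new elements being an unhindered methide made in situ beside a tertiary quinol ether and the transannular closure. C2 is controlled by C8a, because only the adduct whose CH2COAr arm lies on the pyran face that carries Ca can bridge, while the other epimer returns to 28 by E1cB loss of O1. Cb is controlled by ring C on C3, which blocks the endo sector so that the enolate, and afterwards the still epimerisable aroyl group, sits exo beside the small bridgehead hydrogen of C2. Ca is controlled by that exo enolate, since on the eclipsed two-carbon bridge the methide ring has to turn endo (trans to the aroyl group, below C4a), which is also the less strained of the two trans arrangements and the only one from which ring B can later reach C7. The step needs oxidation of the primary benzylic phenol in preference to the product phenol, and closure faster than a 1,2-shift from C8a to Ca or capture of Ca by water, which the near-stoichiometric charge of Ag2O, the etherification of O1 before oxidation, the molecular sieves and the 1,3-diaxial proximity of Cb and Ca are meant to secure.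

Step 21
Reactants: 31 oxabicyclic phenol
Product: 32 ring B 4-O-MOM ether of 31
Conditions: MOMCl, i-Pr2NEt, CH2Cl2, 0 °C to rt
Reagents that add atoms: chloromethyl methyl ether (MOMCl), COCCl
Why: Williamson-type O-alkylation caps the ring B phenol so that it can neither be oxidised again at Ca in step 23 nor reopen the Cb–Ca bond, and the cap leaves with the other MOM groups in the last step.

Step 22
Reactants: 32 penta-MOM diketone
Product: 33 diol (C6 ring carbinol and ring D benzylic carbinol, both as epimer mixtures)
Conditions: i-Bu2AlH (3 equiv), CH2Cl2, −78 °C; then aq. potassium sodium tartrate (KNaC4H4O6)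
Reagents that add atoms: none
Why: Hydride 1,2-reduction is applied to both carbonyl groups on purpose, because the hindered donor-substituted aroyl ketone cannot be reduced while the C6 dienone is spared, and the two new carbinol centres are irrelevant since one is reoxidised and the other removed.

Step 23
Reactants: 33 diol
Product: 34 C6 dienone with the ring D benzylic alcohol retained
Conditions: activated MnO2 (10 equiv), CH2Cl2, 0 °C, short contact
Reagents that add atoms: none
Why: Allylic alcohol oxidation with MnO2 should take the open bis-allylic ring carbinol far faster than the α-branched ortho-methoxy benzylic carbinol, it restores the dienone before any acid is used because the cyclohexadienol would ionise and rearrange, and over-oxidised material is simply 32 and re-enters at step 22.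

Step 24
Reactants: 34 hydroxy dienone
Product: 35 penta-MOM ether with the 2-methoxy-4-(methoxymethoxy)benzyl group exo on Cb
Conditions: Et3SiH (5 equiv), TFA (5 equiv), CH2Cl2, −40 °C; NaHCO3 quench
Reagents that add atoms: none
Why: Ionic hydrogenation works because the 2,4-dialkoxybenzylic alcohol ionises at low temperature to a strongly stabilised cation that the silane captures well before the much less electrophilic protonated trienone or the MOM acetals respond, and Cb is not touched.

Step 25
Reactants: 35 penta-MOM ether
Product: 37 target CNP0246028.1 (C2 S, Cb S, Ca R, C7 S, C8a R), via alpha-diketone 36 (not isolated)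
Conditions: 2 M HCl, MeOH–THF, 40 °C, argon
Reagents that add atoms: none
Why: Acid-catalysed acetal exchange removes the five MOM groups as methylal, the freed C7 enol tautomerises to the α-diketone, and an intramolecular Friedel–Crafts hydroxyalkylation by the ring B carbon para to its 3-hydroxyl closes the bicyclo[3.3.1]nonane, C7 being set by the endo ring B that can reach only one face of the ketone and the bridgehead α-keto carbinol being unable to ionise further.

## Compound list

1 | 2-bromo-4,5-dimethoxybenzaldehyde | COc1cc(Br)c(C=O)cc1OC | starting material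
2 | 2-bromo-4,5-dihydroxybenzaldehyde | O=Cc1cc(O)c(O)cc1Br | intermediate
3 | 2-bromo-5-hydroxy-4-(methoxymethoxy)benzaldehyde | O=Cc1cc(O)c(OCOC)cc1Br | intermediate
4 | 2-bromo-4-(methoxymethoxy)-5-(tetrahydropyran-2-yloxy)benzaldehyde | O=Cc1cc(OC2CCCCO2)c(OCOC)cc1Br | intermediate
5 | 2,6-dimethoxyphenol | COc1cccc(OC)c1O | starting material
6 | 1,3-dimethoxy-2-(methoxymethoxy)benzene | COCOc1c(OC)cccc1OC | intermediate
7 | 1-bromo-2,4-dimethoxy-3-(methoxymethoxy)benzene | COc1ccc(Br)c(OC)c1OCOC | intermediate
8 | 2-[2,4-dimethoxy-3-(methoxymethoxy)phenyl]acetonitrile | N#CCc1ccc(OC)c(OCOC)c1OC | intermediate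
9 | (Z)-bromo diarylacrylonitrile (nitrile cis to ring A) | N#C/C(c1ccc(OC)c(OCOC)c1OC)=C\c1cc(OC2CCCCO2)c(OCOC)cc1Br | intermediate
10 | 3,4-dihydroxybenzaldehyde | O=Cc1ccc(O)c(O)c1 | starting material
11 | 3-hydroxy-4-(triisopropylsilyloxy)benzaldehyde | O=Cc1ccc(O[Si](C(C)C)(C(C)C)C(C)C)c(O)c1 | intermediate
12 | 3-(methoxymethoxy)-4-(triisopropylsilyloxy)benzaldehyde | O=Cc1ccc(O[Si](C(C)C)(C(C)C)C(C)C)c(OCOC)c1 | intermediate
13 | [3-(methoxymethoxy)-4-(triisopropylsilyloxy)phenyl]methanol | OCc1ccc(O[Si](C(C)C)(C(C)C)C(C)C)c(OCOC)c1 | intermediate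
14 | 4-(chloromethyl)-2-(methoxymethoxy)-1-(triisopropylsilyloxy)benzene | ClCc1ccc(O[Si](C(C)C)(C(C)C)C(C)C)c(OCOC)c1 | intermediate
15 | benzylzinc chloride from 14 | Cl[Zn]Cc1ccc(O[Si](C(C)C)(C(C)C)C(C)C)c(OCOC)c1 | intermediate
16 | (Z)-diarylacrylonitrile with ring B benzyl on C8a | N#C/C(c1ccc(OC)c(OCOC)c1OC)=C\c1cc(OC2CCCCO2)c(OCOC)cc1Cc1ccc(O[Si](C(C)C)(C(C)C)C(C)C)c(OCOC)c1 | intermediate
17 | N-(diisobutylalumino) aldimine of 18 | CC(C)C[Al](CC(C)C)N=C/C(c1ccc(OC)c(OCOC)c1OC)=C\c1cc(OC2CCCCO2)c(OCOC)cc1Cc1ccc(O[Si](C(C)C)(C(C)C)C(C)C)c(OCOC)c1 | intermediate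
18 | (Z)-2,3-diarylacrolein (CHO cis to ring A) | O=C/C(c1ccc(OC)c(OCOC)c1OC)=C\c1cc(OC2CCCCO2)c(OCOC)cc1Cc1ccc(O[Si](C(C)C)(C(C)C)C(C)C)c(OCOC)c1 | intermediate
19 | 1-(4-hydroxy-2-methoxyphenyl)ethanone | COc1cc(O)ccc1C(C)=O | starting material
20 | 1-[2-methoxy-4-(methoxymethoxy)phenyl]ethanone | COc1cc(OCOC)ccc1C(C)=O | intermediate
21 | aldol adduct (C2 carbinol, racemic) | COc1cc(OCOC)ccc1C(=O)CC(O)/C(c1ccc(OC)c(OCOC)c1OC)=C\c1cc(OC2CCCCO2)c(OCOC)cc1Cc1ccc(O[Si](C(C)C)(C(C)C)C(C)C)c(OCOC)c1 | intermediate
22 | allylic mesylate of 21 | COc1cc(OCOC)ccc1C(=O)CC(OS(C)(=O)=O)/C(c1ccc(OC)c(OCOC)c1OC)=C\c1cc(OC2CCCCO2)c(OCOC)cc1Cc1ccc(O[Si](C(C)C)(C(C)C)C(C)C)c(OCOC)c1 | intermediate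
23 | (2E,4E)-dienone, C6–OTHP, ring B–OTIPS | COc1cc(OCOC)ccc1C(=O)/C=C/C(c1ccc(OC)c(OCOC)c1OC)=C\c1cc(OC2CCCCO2)c(OCOC)cc1Cc1ccc(O[Si](C(C)C)(C(C)C)C(C)C)c(OCOC)c1 | intermediate
24 | (2E,4E)-dienone, C6–OH free | COc1cc(OCOC)ccc1C(=O)/C=C/C(c1ccc(OC)c(OCOC)c1OC)=C\c1cc(O)c(OCOC)cc1Cc1ccc(O[Si](C(C)C)(C(C)C)C(C)C)c(OCOC)c1 | intermediate
25 | racemic C8a hydroperoxy dienone | COc1cc(OCOC)ccc1C(=O)/C=C/C(c1ccc(OC)c(OCOC)c1OC)=C\C1=CC(=O)C(OCOC)=CC1(OO)Cc1ccc(O[Si](C(C)C)(C(C)C)C(C)C)c(OCOC)c1 | intermediate
26 | racemic para-quinol, ring B–OTIPS | COc1cc(OCOC)ccc1C(=O)/C=C/C(c1ccc(OC)c(OCOC)c1OC)=C\C1=CC(=O)C(OCOC)=CC1(O)Cc1ccc(O[Si](C(C)C)(C(C)C)C(C)C)c(OCOC)c1 | intermediate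
27 | (S)-para-quinol, ring B–OTIPS | COc1cc(OCOC)ccc1C(=O)/C=C/C(c1ccc(OC)c(OCOC)c1OC)=C\C1=CC(=O)C(OCOC)=C[C@@]1(O)Cc1ccc(O[Si](C(C)C)(C(C)C)C(C)C)c(OCOC)c1 | intermediate
28 | (S)-para-quinol, ring B 4-OH free (key-step precursor) | COc1cc(OCOC)ccc1C(=O)/C=C/C(c1ccc(OC)c(OCOC)c1OC)=C\C1=CC(=O)C(OCOC)=C[C@@]1(O)Cc1ccc(O)c(OCOC)c1 | intermediate
29 | dihydropyran ketone (O1–C2 closed, CH2COAr arm cis to Ca) | COc1cc(OCOC)ccc1C(=O)C[C@@H]2O[C@]3(C=C(OCOC)C(=O)C=C3C=C2c2ccc(OC)c(OCOC)c2OC)Cc1ccc(O)c(OCOC)c1 | intermediate
30 | para-quinone methide of 29 | COc1cc(OCOC)ccc1C(=O)C[C@@H]2O[C@]3(C=C(OCOC)C(=O)C=C3C=C2c2ccc(OC)c(OCOC)c2OC)C=C1C=CC(=O)C(OCOC)=C1 | intermediate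
31 | oxabicyclo[3.2.1]octadiene dienone, aroyl exo on Cb, ring B phenol endo on Ca (key-step product) | COc1cc(OCOC)ccc1C(=O)[C@@H]1[C@@H]2O[C@]3(C=C(OCOC)C(=O)C=C3C=C2c2ccc(OC)c(OCOC)c2OC)[C@H]1c1ccc(O)c(OCOC)c1 | intermediate
32 | ring B 4-O-MOM ether of 31 | COc1cc(OCOC)ccc1C(=O)[C@@H]1[C@@H]2O[C@]3(C=C(OCOC)C(=O)C=C3C=C2c2ccc(OC)c(OCOC)c2OC)[C@H]1c1ccc(OCOC)c(OCOC)c1 | intermediate
33 | diol (C6 and benzylic carbinols, epimer mixtures) | COc1cc(OCOC)ccc1C(O)[C@@H]1[C@@H]2O[C@]3(C=C(OCOC)C(O)C=C3C=C2c2ccc(OC)c(OCOC)c2OC)[C@H]1c1ccc(OCOC)c(OCOC)c1 | intermediate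
34 | C6 dienone with benzylic alcohol | COc1cc(OCOC)ccc1C(O)[C@@H]1[C@@H]2O[C@]3(C=C(OCOC)C(=O)C=C3C=C2c2ccc(OC)c(OCOC)c2OC)[C@H]1c1ccc(OCOC)c(OCOC)c1 | intermediate
35 | deoxygenated penta-MOM ether | COc1cc(OCOC)ccc1C[C@@H]1[C@@H]2O[C@]3(C=C(OCOC)C(=O)C=C3C=C2c2ccc(OC)c(OCOC)c2OC)[C@H]1c1ccc(OCOC)c(OCOC)c1 | intermediate
36 | deprotected C6,C7 alpha-diketone | COc1cc(O)ccc1C[C@@H]1[C@@H]2O[C@]3(CC(=O)C(=O)C=C3C=C2c2ccc(OC)c(O)c2OC)[C@H]1c1ccc(O)c(O)c1 | intermediate
37 | CNP0246028.1 | COc1cc(O)ccc1C[C@@H]1[C@@H]2O[C@@]34C[C@@](O)(C(=O)C=C3C=C2c2ccc(OC)c(O)c2OC)c2cc(O)c(O)cc2[C@@H]14 | target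

## Step count and risk

Total step count: 25.
Longest linear sequence: 17 steps (steps 1–3, 7, 12, 13, 15–25). The branches from 5 and from 10 are equally long.

**1. Step 20 (carries the label).**
- What may go wrong:
  - further oxidation of the product phenol at its Ca–H bond;
  - a 1,2-shift of a ring A carbon from C8a to Ca in the still open alkoxide, which expands the ring;
  - capture of the unhindered methide by water or by itself;
  - attack on the wrong face of Ca, which enolisation cannot repair.

**2. Step 25.**
- What may go wrong: once C7 is a ketone, loss of O1 from C8a by vinylogous β-elimination (ring A drifting to an ortho-quinone) may outrun the arylation. Formaldehyde equivalents may also alkylate the freed phenol rings.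
- Fallback, from 35 back to 37: the ring is closed while the phenols are still protected. MgBr2·OEt2 in CH2Cl2–Et2O at 0 °C, chelated between the C6 carbonyl and the C7 oxygen, should cleave only the enol MOM ether and give the tetra-MOM diosphenol F1. Sc(OTf)3 (10 mol %) in CH2Cl2 should hold the chelated diketone tautomer and promote the Friedel–Crafts hydroxyalkylation by the dialkoxy ring B, giving the tetra-MOM ether of the target F2. HCl in MeOH then removes the aryl MOM groups from a skeleton that no longer has a ketone β to O1.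

**3. Step 24.**
- What may go wrong:
  - loss of the Cb proton from the benzylic cation followed by reprotonation, which erodes the Cb configuration;
  - cleavage of C2–Cb pushed by O1 in a retro-Prins manner;
  - hydride delivery to the acid-activated trienone;
  - premature loss of MOM groups.
- Fallback, from 34 back to 35: the cationic deoxygenation is replaced by a radical one (Barton–McCombie). 1,1'-Thiocarbonyldiimidazole and DMAP in toluene should give the benzylic imidazolylthiocarbonyl ester F3. Bu3SnH with AIBN in toluene at 80 °C then replaces the C–O bond by C–H without any acid.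

## Further compounds

F1 | step 25 | C7 diosphenol with four aryl MOM ethers | COc1cc(OCOC)ccc1C[C@@H]1[C@@H]2O[C@]3(C=C(O)C(=O)C=C3C=C2c2ccc(OC)c(OCOC)c2OC)[C@H]1c1ccc(OCOC)c(OCOC)c1
F2 | step 25 | tetra-MOM ether of 37 | COc1cc(OCOC)ccc1C[C@@H]1[C@@H]2O[C@@]34C[C@@](O)(C(=O)C=C3C=C2c2ccc(OC)c(OCOC)c2OC)c2cc(OCOC)c(OCOC)cc2[C@@H]14
F3 | step 24 | benzylic O-(imidazol-1-ylthiocarbonyl) derivative of 34 | COc1cc(OCOC)ccc1C(OC(=S)n1ccnc1)[C@@H]1[C@@H]2O[C@]3(C=C(OCOC)C(=O)C=C3C=C2c2ccc(OC)c(OCOC)c2OC)[C@H]1c1ccc(OCOC)c(OCOC)c1
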